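Ring A is disconnected at C3–C4 (drimane numbering). All ten carbons of (R)-carvone become C4 with both its methyls, C5, C6, C7, C8 with its methyl, C9 and C10; the isopropenyl group is the latent gem-dimethyl carbon C4. The key step exploits this quaternary C4 next to the trans ring fusion C5–C10. Iron-hydride hydrogen-atom transfer turns the isopropenyl group into the tertiary C4 radical, which closes ring A onto C3 of a 2-sulfonylallyl chain in one operation, forming C3–C4 and the gem-dimethyl centre. The precursor is carvone carrying, at the future C10, a methyl and a 2-(phenylsulfonyl)allyl group trans to the isopropenyl group.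

Key step: step 5

Remark: the sulfone must sit on the central allyl carbon; bromination–dehydrobromination of allyl phenyl sulfone would place it on the terminal carbon, so the allyl bromide is built from phenyl vinyl sulfone instead.
Remark: drimane numbering is used for all bicyclic compounds; 4 is carried on as its C6 epimer mixture and 11 as whichever C2 epimer forms, because both centres are erased later.

Step 1
Reactants: 1 (R)-(−)-carvone; 2 iodomethane
Product: 4 6-methylcarvone, via carvone lithium enolate 3 (not isolated)
Conditions: LiN(i-Pr)2, THF, −78 °C; MeI, −78 → 0 °C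
Reagents that add atoms: iodomethane (2), CI
Why: Kinetic α′-deprotonation and SN2 C-methylation of the cross-conjugated lithium enolate (enolate alkylation); the new C6 centre should form mainly trans to the isopropenyl group but becomes an enolate carbon again in step 4, so its configuration is immaterial.

Step 2
Reactants: 5 phenyl vinyl sulfone; 6 formaldehyde
Product: 7 2-(phenylsulfonyl)prop-2-en-1-ol
Conditions: aq. CH2O (37 %), DABCO, THF, rt
Reagents that add atoms: formaldehyde (6), C=O
Why: Morita–Baylis–Hillman reaction: DABCO adds to the vinyl sulfone, the α-sulfonyl carbanion captures formaldehyde and loss of the amine returns the alkene with the sulfone on the central carbon, the regiochemistry the ring closure needs.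

Step 3
Reactants: 7 2-(phenylsulfonyl)prop-2-en-1-ol
Product: 8 3-bromo-2-(phenylsulfonyl)prop-1-ene
Conditions: PBr3, Et2O, 0 °C → rt
Reagents that add atoms: phosphorus tribromide, BrP(Br)Br
Why: Bromination of a primary allylic alcohol with PBr3 through a bromophosphite; SN2 and SN2′ displacement lead to the same bromide because the allyl unit is symmetric about the sulfonyl carbon.

Step 4
Reactants: 4 6-methylcarvone; 8 3-bromo-2-(phenylsulfonyl)prop-1-ene
Product: 10 6-methyl-6-[2-(phenylsulfonyl)allyl]carvone, via 6-methylcarvone lithium enolate 9 (not isolated)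
Conditions: LiN(i-Pr)2, THF, −78 °C; 8, −78 → −20 °C
Reagents that add atoms: 3-bromo-2-(phenylsulfonyl)prop-1-ene (8), BrCC(=C)S(=O)(=O)c1ccccc1
Why: Enolate alkylation: the tetrasubstituted lithium enolate attacks the CH2 terminus of 8 with loss of bromide (SN2′ addition–elimination) on the face anti to the neighbouring isopropenyl group, so the quaternary centre (future C10) should carry the chain trans and the methyl cis to that group.

Step 5
Reactants: 10 6-methyl-6-[2-(phenylsulfonyl)allyl]carvone
Product: 11 2α-(phenylsulfonyl)-11-nordrim-7-en-9-one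
Conditions: Fe(acac)3 (30 mol %), PhSiH3, EtOH/(CH2OH)2 5:1, high dilution, 60 °C
Reagents that add atoms: none
Why: Trivalent iron and PhSiH3 form an iron hydride that transfers a hydrogen atom to the CH2 of the isopropenyl group; the resulting nucleophilic tertiary C4 radical adds to the unsubstituted terminus C3 of the 2-sulfonylallyl unit, and the α-sulfonyl radical is reduced by divalent iron and protonated by ethanol, which returns trivalent iron. The closest known reaction type is the iron-hydride hydrogen-atom-transfer reductive olefin coupling (Giese type), run here intramolecularly. Ring A closes in the 6-endo-trig mode, because 5-exo attack would have to bond to the fully substituted, sulfone-bearing C2 and would leave an unstabilised primary radical. The trans ring fusion is inherited, not created: C1 and C4 already sit trans on ring B (C5 from carvone, C10 from the anti alkylation of step 4), so only the trans-decalin with the axial C10 methyl can form; the one new centre, C2, is set by protonation, expected to leave the sulfone equatorial, and is deleted in step 6. The step needs hydrogen transfer to the isopropenyl group in preference to the enone and the vinyl sulfone, which the preference of the hydridic iron hydride for the electron-rich 1,1-disubstituted alkene should secure, and 6-endo regiochemistry, which the sulfone on the internal alkene carbon secures.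

Step 6
Reactants: 11 2α-(phenylsulfonyl)-11-nordrim-7-en-9-one
Product: 13 11-nordrim-8-en-9-yl trifluoromethanesulfonate, via C9 lithium enolate 12 (not isolated)
Conditions: Li, NH3(l)/THF, t-BuOH (2 equiv), −78 °C; isoprene; evaporate NH3; PhNTf2 (excess), THF, −78 °C → rt
Reagents that add atoms: N-phenylbis(trifluoromethanesulfonimide), O=S(=O)(N(c1ccccc1)S(=O)(=O)C(F)(F)F)C(F)(F)F
Why: Dissolving-metal reduction: electron transfer cleaves the C2–S bond (reductive desulfonylation, erasing the C2 centre) and reduces the enone to the C8–C9 lithium enolate, the only regioisomer possible beside quaternary C10, which PhNTf2 O-sulfonylates to the enol triflate.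

Step 7
Reactants: 14 5-bromovanillin
Product: 16 2-bromo-6-methoxybenzene-1,4-diol, via aryl formate 15 (not isolated)
Conditions: H2O2 (30 %), aq. NaOH, rt; then HCl, Na2S2O4 work-up
Reagents that add atoms: hydrogen peroxide, OO
Why: Dakin oxidation: hydroperoxide adds to the aldehyde para to the phenoxide, aryl migration gives the formate and hydrolysis in the same flask gives the hydroquinone.

Step 8
Reactants: 16 2-bromo-6-methoxybenzene-1,4-diol; 2 iodomethane
Product: 17 1-bromo-2,3,5-trimethoxybenzene
Conditions: MeI, K2CO3, acetone, reflux
Reagents that add atoms: iodomethane (2), CI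
Why: Williamson ether synthesis: both phenoxides are O-methylated by SN2 reaction with iodomethane.

Step 9
Reactants: 17 1-bromo-2,3,5-trimethoxybenzene
Product: 19 trimethyl(2,3,5-trimethoxyphenyl)stannane, via 2,3,5-trimethoxyphenyllithium 18 (not isolated)
Conditions: n-BuLi, THF, −78 °C; Me3SnCl, −78 °C → rt
Reagents that add atoms: chlorotrimethylstannane, C[Sn](C)(C)Cl
Why: Bromine–lithium exchange followed by electrophilic stannylation of the aryllithium, which the flanking methoxy group stabilises.

Step 10
Reactants: 13 11-nordrim-8-en-9-yl trifluoromethanesulfonate; 19 trimethyl(2,3,5-trimethoxyphenyl)stannane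
Product: 20 11-(2,3,5-trimethoxyphenyl)drim-8-en-11-one
Conditions: Pd2(dba)3 (cat.), AsPh3, LiCl, CO (1 atm), NMP, 70 °C
Reagents that add atoms: trimethyl(2,3,5-trimethoxyphenyl)stannane (19), COc1cc(OC)cc([Sn](C)(C)C)c1OC; carbon monoxide, [C-]#[O+]
Why: Carbonylative Stille coupling: zerovalent palladium inserts into the enol triflate, CO insertion gives an acylpalladium (favoured at the hindered alkenyl centre), and transmetalation with the arylstannane and reductive elimination give the aryl alkenyl ketone without touching C5 or C10.

Step 11
Reactants: 20 11-(2,3,5-trimethoxyphenyl)drim-8-en-11-one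
Product: 21 (E)-11-(dimethylphenylsilyloxy)-11-(2,3,5-trimethoxyphenyl)-8β-methyl-drim-9(11)-ene
Conditions: RhCl(PPh3)3 (cat.), PhMe2SiH, toluene, 60 °C
Reagents that add atoms: dimethylphenylsilane, C[SiH](C)c1ccccc1
Why: Rhodium-catalysed 1,4-hydrosilylation of an enone with a monohydrosilane: silicon goes to oxygen and hydrogen to C8 through the s-cis-bound enone, which should place the siloxy group cis to C8, and hydrogen should enter the α face of C8 opposite the axial C10 methyl, setting the 8β-methyl centre (the arrangement that also avoids allylic 1,3-strain with the new exocyclic alkene).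

Step 12
Reactants: 21 (E)-11-(dimethylphenylsilyloxy)-11-(2,3,5-trimethoxyphenyl)-8β-methyl-drim-9(11)-ene
Product: 23 (E)-11-(2,3,5-trimethoxyphenyl)-8β-methyl-drim-9(11)-en-11-yl trifluoromethanesulfonate, via C11 lithium enolate 22 (not isolated)
Conditions: MeLi, THF, 0 °C; N-(5-chloropyridin-2-yl)bis(trifluoromethanesulfonimide), −78 → 0 °C
Reagents that add atoms: N-(5-chloropyridin-2-yl)bis(trifluoromethanesulfonimide), O=S(=O)(N(c1ccc(Cl)cn1)S(=O)(=O)C(F)(F)F)C(F)(F)F
Why: Cleavage of the silyl enol ether by MeLi gives the configurationally stable tetrasubstituted lithium enolate, which the pyridyl triflimide O-sulfonylates (enol triflate formation) with retention of the alkene geometry.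

Step 13
Reactants: 23 (E)-11-(2,3,5-trimethoxyphenyl)-8β-methyl-drim-9(11)-en-11-yl trifluoromethanesulfonate
Product: 24 (E)-11-chloro-11-(2,3,5-trimethoxyphenyl)-8β-methyl-drim-9(11)-ene
Conditions: Ni(OAc)2·4H2O (cat.), 1,5-cyclooctadiene, Zn (cat.), LiCl, DMA/THF, rt
Reagents that add atoms: lithium chloride, [Li+].[Cl-]
Why: Nickel-catalysed triflate–halide exchange of enol triflates: oxidative addition of zerovalent nickel, triflate/chloride exchange and C–Cl reductive elimination should proceed with retention at the alkenyl carbon, and the tetrasubstituted alkene offers no hydride pathway for isomerisation.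

Step 14
Reactants: 24 (E)-11-chloro-11-(2,3,5-trimethoxyphenyl)-8β-methyl-drim-9(11)-ene
Product: 25 target quinone CNP0249629.1
Conditions: (NH4)2Ce(NO3)6, MeCN/H2O, 0 °C
Reagents that add atoms: water, O
Why: Oxidative demethylation of the para-dimethoxy pair by tetravalent cerium should give the 2-methoxy-1,4-benzoquinone, with the third methoxy group retained and the vinyl chloride and the three stereocentres inert to the oxidant.

Compound list
1 | (R)-(−)-carvone | CC1=CC[C@H](CC1=O)C(C)=C | starting material
2 | iodomethane | CI | starting material
3 | carvone lithium enolate (cross-conjugated, C1=C6) | CC1=CC[C@H](C=C1O[Li])C(C)=C | intermediate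
4 | 6-methylcarvone, trans (5R,6S) epimer drawn, used as the C6 epimer mixture | O=C1C(C)=CC[C@@H](C(C)=C)[C@@H]1C | intermediate
5 | phenyl vinyl sulfone | C=CS(=O)(=O)c1ccccc1 | starting material
6 | formaldehyde (37 % aqueous) | C=O | starting material
7 | 2-(phenylsulfonyl)prop-2-en-1-ol | OCC(=C)S(=O)(=O)c1ccccc1 | intermediate
8 | 3-bromo-2-(phenylsulfonyl)prop-1-ene | BrCC(=C)S(=O)(=O)c1ccccc1 | intermediate
9 | 6-methylcarvone lithium enolate (tetrasubstituted, C1=C6) | [Li]OC1=C(C)[C@H](C(C)=C)CC=C1C | intermediate
10 | 6-methyl-6-[2-(phenylsulfonyl)allyl]carvone: 2,6-dimethyl-6-[2-(phenylsulfonyl)prop-2-en-1-yl]-5-(prop-1-en-2-yl)cyclohex-2-en-1-one, sulfonylallyl trans and 6-methyl cis to the isopropenyl group | O=C2C(C)=CC[C@@H](C(C)=C)[C@]2(C)CC(=C)S(=O)(=O)c1ccccc1 | intermediate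
11 | 2α-(phenylsulfonyl)-11-nordrim-7-en-9-one: trans-fused 2,5,5,8a-tetramethyl-7-(phenylsulfonyl)-4a,5,6,7,8,8a-hexahydronaphthalen-1(4H)-one, 5α-H, 10β-CH3, equatorial sulfone | O=C2C(C)=CC[C@H]3C(C)(C)C[C@H](S(=O)(=O)c1ccccc1)C[C@]23C | intermediate
12 | lithium 11-nordrim-8-en-9-olate (5α-H, 10β-CH3) | [Li]OC2=C(C)CC[C@H]3C(C)(C)CCC[C@]23C | intermediate
13 | 11-nordrim-8-en-9-yl trifluoromethanesulfonate (5α-H, 10β-CH3) | O=S(=O)(OC2=C(C)CC[C@H]3C(C)(C)CCC[C@]23C)C(F)(F)F | intermediate
14 | 5-bromovanillin | COc1cc(C=O)cc(Br)c1O | starting material
15 | 3-bromo-4-hydroxy-5-methoxyphenyl formate | COc1cc(OC=O)cc(Br)c1O | intermediate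
16 | 2-bromo-6-methoxybenzene-1,4-diol | COc1cc(O)cc(Br)c1O | intermediate
17 | 1-bromo-2,3,5-trimethoxybenzene | COc1cc(OC)cc(Br)c1OC | intermediate
18 | 2,3,5-trimethoxyphenyllithium | [Li]c1cc(OC)cc(OC)c1OC | intermediate
19 | trimethyl(2,3,5-trimethoxyphenyl)stannane | COc1cc(OC)cc([Sn](C)(C)C)c1OC | intermediate
20 | 11-(2,3,5-trimethoxyphenyl)drim-8-en-11-one (aryl ketone on C9; 5α-H, 10β-CH3) | COc1cc(OC)cc(C(=O)C2=C(C)CC[C@H]3C(C)(C)CCC[C@]23C)c1OC | intermediate
21 | (E)-11-(dimethylphenylsilyloxy)-11-(2,3,5-trimethoxyphenyl)-8β-methyl-drim-9(11)-ene, siloxy group cis to C8 | COc1cc(OC)cc(/C(O[Si](C)(C)c4ccccc4)=C2/[C@@H](C)CC[C@H]3C(C)(C)CCC[C@]23C)c1OC | intermediate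
22 | C11 lithium enolate, O–Li cis to C8, 8β-CH3 | COc1cc(OC)cc(/C(O[Li])=C2/[C@@H](C)CC[C@H]3C(C)(C)CCC[C@]23C)c1OC | intermediate
23 | (E)-11-(2,3,5-trimethoxyphenyl)-8β-methyl-drim-9(11)-en-11-yl trifluoromethanesulfonate, triflate cis to C8 | COc1cc(OC)cc(/C(OS(=O)(=O)C(F)(F)F)=C2/[C@@H](C)CC[C@H]3C(C)(C)CCC[C@]23C)c1OC | intermediate
24 | (E)-11-chloro-11-(2,3,5-trimethoxyphenyl)-8β-methyl-drim-9(11)-ene, chlorine cis to C8 | COc1cc(OC)cc(/C(Cl)=C2/[C@@H](C)CC[C@H]3C(C)(C)CCC[C@]23C)c1OC | intermediate
25 | CNP0249629.1: 2-methoxy-6-[(E)-chloro(drimane C9-ylidene)methyl]-1,4-benzoquinone, 5α-H, 8β-CH3, 10β-CH3, chlorine cis to C8 | COC1=CC(=O)C=C(/C(Cl)=C2/[C@@H](C)CC[C@H]3C(C)(C)CCC[C@]23C)C1=O | target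

Total step count: 14.
Longest linear sequence: 10 steps (steps 2, 3, 4, 5, 6, 10, 11, 12, 13, 14, counted from phenyl vinyl sulfone); 9 steps from (R)-carvone.

Steps most likely to fail

Step 11. The aroyl group on the tetrasubstituted C8–C9 alkene is twisted out of conjugation, so hydride delivery to C8 may be slow, the carbonyl may be hydrosilylated in the 1,2 sense, or reaction through a conformer other than s-cis may erode the enol ether geometry. The fallback sets out from 20 and forms the enolate by electron transfer instead of metal-hydride delivery: Li in NH3/THF with one equivalent of t-BuOH at −78 °C should reduce the enone, with protonation of C8 from the α face, directly to lithium enolate 22. After isoprene quench and removal of NH3 the enolate is triflated with the pyridyl triflimide, and the route is rejoined at 23, any geometrical isomer being removed by chromatography there or at 24.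

Step 13. Oxidative addition into the crowded tetrasubstituted enol triflate may stall, or reversible steps at nickel may scramble the alkene geometry. The fallback sets out from 23 and replaces direct C–Cl reductive elimination by tin–halogen exchange: Pd(PPh3)4, Me3SnSnMe3 and LiCl in THF at 65 °C should give the (E)-alkenyltrimethylstannane F1 with retention, and CuCl2 in THF at rt should then chlorodestannylate it with retention, returning to the route at 24.

Step 5. Hydrogen-atom transfer may go to the vinyl sulfone or the enone instead of the isopropenyl group, or the C4 radical may be reduced to an isopropyl group before it closes the ring. The fallback sets out from 10 and generates the same radical site-specifically by halogen abstraction: HBr in AcOH at 0 °C should add in the Markovnikov sense to the isopropenyl group only, giving the tertiary bromide F2. Slow addition of Bu3SnH with AIBN in benzene at 80 °C (tin-hydride Giese cyclisation) should then give the C4 radical, the same 6-endo closure onto C3 and hydrogen transfer to C2, returning to the route at 11.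

Further compounds
F0 | step 11 | none | none
F1 | step 13 | (E)-trimethyl[11-(2,3,5-trimethoxyphenyl)-8β-methyl-drim-9(11)-en-11-yl]stannane | COc1cc(OC)cc(/C([Sn](C)(C)C)=C2/[C@@H](C)CC[C@H]3C(C)(C)CCC[C@]23C)c1OC
F2 | step 5 | 5-(2-bromopropan-2-yl)-2,6-dimethyl-6-[2-(phenylsulfonyl)prop-2-en-1-yl]cyclohex-2-en-1-one, configuration as in 10 | O=C2C(C)=CC[C@@H](C(C)(C)Br)[C@]2(C)CC(=C)S(=O)(=O)c1ccccc1
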